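**Plan**

1. Numbering used throughout: decalin C1–C10 (C5 and C10 are the ring-fusion atoms; C3 carries =CMe2, C4 the acid chain, C5 a methyl, C8 a methyl, C9 a methyl and the benzylic carbon C11). The target is (4S,5R,8S,9S,10R).
2. Retrosynthesis: the aryl acetate and phenol come from a dimethoxyarene, and the C4 chain from a C4 aldehyde (Wittig, diimide). Both carbocycles are then cut at once through C5–C10 and C3–C4.
3. Enabling feature: ring A is a cyclohexane whose C3 bears an exocyclic tetrasubstituted alkene, flanked by C4 (CH with an acyl-derived chain) and the methyl-bearing quaternary fusion carbon C5. This is the retron of a vinylallene Diels–Alder reaction, with the C6–C9 chain of ring B as the four-atom tether.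
4. Forward: the C8/C9 pair is built on a δ-lactone by two enolate alkylations. The lactone is opened, one end is grown into the (E)-enal (carboalumination) and the other into the vinylallene (hydrozirconation, Negishi coupling). Rings A and B then close together.
5. Stereochemistry: C8 comes from methyl (R)-3-methylglutarate, C9 from alkylation anti to the C8 methyl, and C4, C5 and C10 from the cycloaddition (enal geometry, endo rule, face set by C8/C9).
6. Endgame: two-carbon homologation, diimide reduction, saponification, oxidative demethylation/reduction, and acetylation of the unhindered phenol.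

Key step: step 16

Remark: compounds 1, 5 and 20 are taken as commercial; the allene terminus carries two methyl groups, so the vinylallene has no stereogenic axis.

**Route**

Step 1
Reactants: 1 4-methoxy-2-methylphenol
Product: 2 2-(hydroxymethyl)-4-methoxy-6-methylphenol
Conditions: aq. CH2O (37%), NaOH, H2O, rt
Reagents that add atoms: formaldehyde, C=O
Why: Base-mediated hydroxymethylation of the phenolate (Lederer–Manasse reaction) can occur only at the single free ortho position, because the para and the other ortho position are substituted.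

Step 2
Reactants: 2 2-(hydroxymethyl)-4-methoxy-6-methylphenol
Product: 3 (2,5-dimethoxy-3-methylphenyl)methanol
Conditions: MeI, K2CO3, acetone, reflux
Reagents that add atoms: iodomethane, CI
Why: Williamson etherification with a carbonate base methylates only the acidic phenol and leaves the benzylic alcohol untouched.

Step 3
Reactants: 3 (2,5-dimethoxy-3-methylphenyl)methanol
Product: 4 1-(bromomethyl)-2,5-dimethoxy-3-methylbenzene
Conditions: PBr3, Et2O, 0 °C
Reagents that add atoms: phosphorus tribromide, BrP(Br)Br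
Why: The electron-rich benzylic alcohol is converted into the bromide by bromide displacement of its phosphite ester.

Step 4
Reactants: 5 methyl (R)-3-methylglutarate
Product: 7 (4S)-4-methyloxan-2-one, via (3S)-5-hydroxy-3-methylpentanoic acid 6 (not isolated)
Conditions: LiBH4, THF, 0 °C to reflux; then 2 M HCl, rt
Reagents that add atoms: none
Why: LiBH4 reduces the ester arm while the acid is masked as its lithium carboxylate, and acid then closes the δ-lactone (chemoselective hydride reduction, lactonisation); the stereocentre is untouched and becomes (S) only through the change of CIP priorities.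

Step 5
Reactants: 7 (4S)-4-methyloxan-2-one; 4 1-(bromomethyl)-2,5-dimethoxy-3-methylbenzene
Product: 9 (3R,4S)-3-[(2,5-dimethoxy-3-methylphenyl)methyl]-4-methyloxan-2-one, via lithium enolate 8 (not isolated)
Conditions: LDA, THF, −78 °C; then 4, DMPU, −78 to −40 °C
Reagents that add atoms: none
Why: Alkylation of the lactone enolate with the reactive benzylic bromide should occur anti to the C4 methyl; this centre is planarised again in step 6, so only the regiochemistry matters here.

Step 6
Reactants: 9 (3R,4S)-3-[(2,5-dimethoxy-3-methylphenyl)methyl]-4-methyloxan-2-one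
Product: 11 (3S,4S)-3-[(2,5-dimethoxy-3-methylphenyl)methyl]-3,4-dimethyloxan-2-one, via lithium enolate 10 (not isolated)
Conditions: LDA, THF, −78 to −20 °C; then MeI, DMPU, −78 to −30 °C
Reagents that add atoms: iodomethane, CI
Why: In the half-chair enolate, A(1,2) strain with the arylmethyl group turns the C4 methyl pseudoaxial, so iodomethane should attack the opposite face (enolate alkylation); the new methyl on the quaternary carbon (C9) is therefore trans to the C4 methyl (C8) and the arylmethyl group cis to it.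

Step 7
Reactants: 11 (3S,4S)-3-[(2,5-dimethoxy-3-methylphenyl)methyl]-3,4-dimethyloxan-2-one
Product: 12 (3S,4S)-3-[(2,5-dimethoxy-3-methylphenyl)methyl]-3,4-dimethyloxan-2-ol (both anomers)
Conditions: i-Bu2AlH (1.1 equiv), toluene, −78 °C
Reagents that add atoms: none
Why: Partial hydride reduction of a hindered lactone stops at the lactol because the tetrahedral aluminate is stable at low temperature.

Step 8
Reactants: 12 (3S,4S)-3-[(2,5-dimethoxy-3-methylphenyl)methyl]-3,4-dimethyloxan-2-ol
Product: 13 (3S,4S)-4-[(2,5-dimethoxy-3-methylphenyl)methyl]-3,4-dimethylhex-5-yn-1-ol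
Conditions: dimethyl (1-diazo-2-oxopropyl)phosphonate, K2CO3, MeOH, rt
Reagents that add atoms: dimethyl (1-diazo-2-oxopropyl)phosphonate, COP(=O)(OC)C(=[N+]=[N-])C(C)=O
Why: The lactol opens to the hydroxy aldehyde under the basic conditions and the aldehyde carbon (C10) is homologated to the terminal alkyne (Seyferth–Gilbert homologation with the Ohira–Bestmann reagent); the adjacent carbon is quaternary, so nothing can epimerise.

Step 9
Reactants: 13 (3S,4S)-4-[(2,5-dimethoxy-3-methylphenyl)methyl]-3,4-dimethylhex-5-yn-1-ol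
Product: 14 1-[(2S,3S)-2-ethynyl-5-iodo-2,3-dimethylpentyl]-2,5-dimethoxy-3-methylbenzene
Conditions: I2, PPh3, imidazole, CH2Cl2, 0 °C
Reagents that add atoms: iodine, II
Why: Appel-type iodination turns the unhindered primary alcohol into the iodide by iodide displacement of the alkoxyphosphonium ion.

Step 10
Reactants: 14 1-[(2S,3S)-2-ethynyl-5-iodo-2,3-dimethylpentyl]-2,5-dimethoxy-3-methylbenzene
Product: 16 1-[(2S,3S)-5-iodo-2-[(E)-2-iodoethenyl]-2,3-dimethylpentyl]-2,5-dimethoxy-3-methylbenzene, via alkenylzirconocene chloride 15 (not isolated)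
Conditions: Cp2Zr(H)Cl, THF, rt; then I2, 0 °C
Reagents that add atoms: iodine, II
Why: Hydrozirconation adds H and Zr syn with zirconium on the terminal carbon, and iodinolysis with retention gives the (E)-iodoalkene (C10=C1); the alkyl iodide is inert to both reagents.

Step 11
Reactants: 16 1-[(2S,3S)-5-iodo-2-[(E)-2-iodoethenyl]-2,3-dimethylpentyl]-2,5-dimethoxy-3-methylbenzene
Product: 17 1-[(2S,3S)-2-[(E)-2-iodoethenyl]-2,3-dimethylhept-6-yn-1-yl]-2,5-dimethoxy-3-methylbenzene
Conditions: lithium acetylide–ethylenediamine complex, DMSO, rt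
Reagents that add atoms: lithium acetylide ethylenediamine complex, [Li]C#C.NCCN
Why: The acetylide displaces the primary alkyl iodide in an SN2 alkylation, while the alkenyl iodide cannot undergo substitution.

Step 12
Reactants: 17 1-[(2S,3S)-2-[(E)-2-iodoethenyl]-2,3-dimethylhept-6-yn-1-yl]-2,5-dimethoxy-3-methylbenzene
Product: 19 methyl (2E,6S,7S,8E)-7-[(2,5-dimethoxy-3-methylphenyl)methyl]-9-iodo-3,6,7-trimethylnona-2,8-dienoate, via alkenyl(dimethyl)alane 18 (not isolated)
Conditions: Me3Al, Cp2ZrCl2 (0.25 equiv), ClCH2CH2Cl, rt; then ClCO2Me, rt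
Reagents that add atoms: trimethylaluminium, C[Al](C)C; methyl chloroformate, COC(=O)Cl
Why: Zirconium-catalysed carboalumination (Negishi) adds methyl and aluminium syn with aluminium on the terminal carbon, and acylation of the alkenylalane with retention gives the (E)-trisubstituted enoate (C5=C4).

Step 13
Reactants: 19 methyl (2E,6S,7S,8E)-7-[(2,5-dimethoxy-3-methylphenyl)methyl]-9-iodo-3,6,7-trimethylnona-2,8-dienoate; 20 3-methylbuta-1,2-diene
Product: 23 methyl (2E,6S,7S,8E)-7-[(2,5-dimethoxy-3-methylphenyl)methyl]-3,6,7,12-tetramethyltrideca-2,8,10,11-tetraenoate, via (3-methylbuta-1,2-dien-1-yl)lithium 21 (not isolated), via bromo(3-methylbuta-1,2-dien-1-yl)zinc 22 (not isolated)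
Conditions: 20, n-BuLi, THF, −78 °C; ZnBr2, −78 to 0 °C; then 19, Pd(PPh3)4 (5 mol %), THF, rt
Reagents that add atoms: none
Why: Negishi cross-coupling of the alkenyl iodide with the allenylzinc reagent proceeds with retention of the E geometry and at the allenyl carbon, since coupling at the propargylic terminus would have to build a quaternary centre.

Step 14
Reactants: 23 methyl (2E,6S,7S,8E)-7-[(2,5-dimethoxy-3-methylphenyl)methyl]-3,6,7,12-tetramethyltrideca-2,8,10,11-tetraenoate
Product: 24 (2E,6S,7S,8E)-7-[(2,5-dimethoxy-3-methylphenyl)methyl]-3,6,7,12-tetramethyltrideca-2,8,10,11-tetraen-1-ol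
Conditions: i-Bu2AlH (2.5 equiv), CH2Cl2, −78 °C
Reagents that add atoms: none
Why: 1,2-Reduction of the enoate by the aluminium hydride gives the allylic alcohol and leaves the vinylallene alone.

Step 15
Reactants: 24 (2E,6S,7S,8E)-7-[(2,5-dimethoxy-3-methylphenyl)methyl]-3,6,7,12-tetramethyltrideca-2,8,10,11-tetraen-1-ol
Product: 25 (2E,6S,7S,8E)-7-[(2,5-dimethoxy-3-methylphenyl)methyl]-3,6,7,12-tetramethyltrideca-2,8,10,11-tetraenal
Conditions: MnO2, CH2Cl2, rt
Reagents that add atoms: none
Why: MnO2 oxidises the allylic alcohol chemoselectively to the (E)-enal under neutral conditions, without touching the allene or the alkene geometry.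

Step 16
Reactants: 25 (2E,6S,7S,8E)-7-[(2,5-dimethoxy-3-methylphenyl)methyl]-3,6,7,12-tetramethyltrideca-2,8,10,11-tetraenal
Product: 26 (1S,4aR,5S,6S,8aR)-5-[(2,5-dimethoxy-3-methylphenyl)methyl]-5,6,8a-trimethyl-2-(propan-2-ylidene)-1,2,4a,5,6,7,8,8a-octahydronaphthalene-1-carbaldehyde
Conditions: Me2AlCl (1.5 equiv), CH2Cl2, −78 to −20 °C
Reagents that add atoms: none
Why: The Me2AlCl-bound (E)-enal C4=C5 (2π) and the s-cis vinylallene C10=C1–C2=C3 (4π) combine in a concerted, asynchronous [4+2] cycloaddition that forms C5–C10 and C3–C4 at once, while the distal allene bond C3=CMe2 takes no part and remains as the exocyclic isopropylidene. The closest known reaction type is the Lewis-acid-promoted intramolecular Diels–Alder reaction of a terminally activated deca-1,7,9-triene, here with a vinylallene as the diene. Ring A (C10–C1–C2–C3–C4–C5) is the cyclohexene made by the cycloaddition itself, and ring B (C5–C6–C7–C8–C9–C10) closes in the same event through bond C5–C10 over the four-carbon tether in a chair-like array, which gives the trans ring fusion. C4 and C5 take their cis relation (formyl and methyl) from the E geometry of the enal, C10 is set trans to the C5 methyl by the endo-formyl, tether-anti transition state, and the absolute sense of all three follows from C8/C9, because the arylmethyl group on C9 should sit pseudoequatorial, anti to the incoming dienophile, with the C8 and C9 methyl groups trans-diaxial. The step needs endo selectivity, secured by the Lewis acid and by the allene methyl that lies over the exo site at C4, and facial selectivity, secured by the size difference between CH2Ar and CH3 on the quaternary carbon next to the diene. Me2AlCl also scavenges protons, which should protect the vinylallene and the β,γ-unsaturated aldehyde product from isomerisation.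

Step 17
Reactants: 26 (1S,4aR,5S,6S,8aR)-5-[(2,5-dimethoxy-3-methylphenyl)methyl]-5,6,8a-trimethyl-2-(propan-2-ylidene)-1,2,4a,5,6,7,8,8a-octahydronaphthalene-1-carbaldehyde
Product: 27 methyl (2E)-3-[(1S,4aR,5S,6S,8aR)-5-[(2,5-dimethoxy-3-methylphenyl)methyl]-5,6,8a-trimethyl-2-(propan-2-ylidene)-1,2,4a,5,6,7,8,8a-octahydronaphthalen-1-yl]prop-2-enoate
Conditions: Ph3P=CHCO2Me, toluene, 80 °C
Reagents that add atoms: methyl (triphenylphosphoranylidene)acetate, COC(=O)C=P(c1ccccc1)(c1ccccc1)c1ccccc1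
Why: Wittig olefination with the stabilised, non-basic ylide adds the two missing chain carbons E-selectively and should not enolise the α-stereocentre C4.

Step 18
Reactants: 27 methyl (2E)-3-[(1S,4aR,5S,6S,8aR)-5-[(2,5-dimethoxy-3-methylphenyl)methyl]-5,6,8a-trimethyl-2-(propan-2-ylidene)-1,2,4a,5,6,7,8,8a-octahydronaphthalen-1-yl]prop-2-enoate
Product: 28 methyl 3-[(1S,4aR,5S,6S,8aR)-5-[(2,5-dimethoxy-3-methylphenyl)methyl]-5,6,8a-trimethyl-2-(propan-2-ylidene)decahydronaphthalen-1-yl]propanoate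
Conditions: 2-nitrobenzenesulfonylhydrazide (excess), Et3N, CH2Cl2, rt
Reagents that add atoms: none
Why: Diimide transfers hydrogen syn to the two disubstituted double bonds (ring C1=C2 and the enoate) but should not reduce the tetrasubstituted isopropylidene, and it cannot cause 1,4-addition or alkene migration (diimide reduction).

Step 19
Reactants: 28 methyl 3-[(1S,4aR,5S,6S,8aR)-5-[(2,5-dimethoxy-3-methylphenyl)methyl]-5,6,8a-trimethyl-2-(propan-2-ylidene)decahydronaphthalen-1-yl]propanoate
Product: 29 3-[(1S,4aR,5S,6S,8aR)-5-[(2,5-dimethoxy-3-methylphenyl)methyl]-5,6,8a-trimethyl-2-(propan-2-ylidene)decahydronaphthalen-1-yl]propanoic acid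
Conditions: LiOH, THF–MeOH–H2O, rt; then 1 M HCl
Reagents that add atoms: lithium hydroxide, [Li+].[OH-]
Why: Saponification of the unhindered methyl ester is done before the base-labile aryl acetate is introduced.

Step 20
Reactants: 29 3-[(1S,4aR,5S,6S,8aR)-5-[(2,5-dimethoxy-3-methylphenyl)methyl]-5,6,8a-trimethyl-2-(propan-2-ylidene)decahydronaphthalen-1-yl]propanoic acid
Product: 31 3-[(1S,4aR,5S,6S,8aR)-5-[(2,5-dihydroxy-3-methylphenyl)methyl]-5,6,8a-trimethyl-2-(propan-2-ylidene)decahydronaphthalen-1-yl]propanoic acid, via quinone 30 (not isolated)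
Conditions: (NH4)2Ce(NO3)6, MeCN–H2O, 0 °C; then Na2S2O4, Et2O–H2O, rt
Reagents that add atoms: water, O
Why: Oxidative demethylation of the 1,4-dimethoxyarene gives the quinone, which dithionite reduces to the hydroquinone; the arene is oxidised more easily than the isolated tetrasubstituted alkene.

Step 21
Reactants: 31 3-[(1S,4aR,5S,6S,8aR)-5-[(2,5-dihydroxy-3-methylphenyl)methyl]-5,6,8a-trimethyl-2-(propan-2-ylidene)decahydronaphthalen-1-yl]propanoic acid
Product: 32 3-[(1S,4aR,5S,6S,8aR)-5-[(5-acetyloxy-2-hydroxy-3-methylphenyl)methyl]-5,6,8a-trimethyl-2-(propan-2-ylidene)decahydronaphthalen-1-yl]propanoic acid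
Conditions: Ac2O (1.05 equiv), pyridine, CH2Cl2, 0 °C; aqueous work-up
Reagents that add atoms: acetic anhydride, CC(=O)OC(C)=O
Why: Acylation should occur at the phenol flanked by two ring hydrogens and not at the phenol between the methyl and the arylmethyl substituent, and any mixed anhydride at the acid is hydrolysed on work-up.

**Compound list**

1 | 4-methoxy-2-methylphenol | COc1ccc(O)c(C)c1 | starting material
2 | 2-(hydroxymethyl)-4-methoxy-6-methylphenol | COc1cc(C)c(O)c(CO)c1 | intermediate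
3 | (2,5-dimethoxy-3-methylphenyl)methanol | COc1cc(C)c(OC)c(CO)c1 | intermediate
4 | 1-(bromomethyl)-2,5-dimethoxy-3-methylbenzene | COc1cc(C)c(OC)c(CBr)c1 | intermediate
5 | methyl (R)-3-methylglutarate, (3R)-5-methoxy-3-methyl-5-oxopentanoic acid | COC(=O)C[C@H](C)CC(=O)O | starting material
6 | (3S)-5-hydroxy-3-methylpentanoic acid | OCC[C@H](C)CC(=O)O | intermediate
7 | (4S)-4-methyloxan-2-one | C[C@H]1CCOC(=O)C1 | intermediate
8 | lithium (4S)-4-methyl-5,6-dihydro-4H-pyran-2-olate (lithium enolate of 7) | C[C@H]1CCOC(O[Li])=C1 | intermediate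
9 | (3R,4S)-3-[(2,5-dimethoxy-3-methylphenyl)methyl]-4-methyloxan-2-one | COc1cc(C)c(OC)c(C[C@H]2C(=O)OCC[C@@H]2C)c1 | intermediate
10 | lithium (4S)-3-[(2,5-dimethoxy-3-methylphenyl)methyl]-4-methyl-5,6-dihydro-4H-pyran-2-olate (lithium enolate of 9) | COc1cc(C)c(OC)c(CC2=C(O[Li])OCC[C@@H]2C)c1 | intermediate
11 | (3S,4S)-3-[(2,5-dimethoxy-3-methylphenyl)methyl]-3,4-dimethyloxan-2-one | COc1cc(C)c(OC)c(C[C@]2(C)C(=O)OCC[C@@H]2C)c1 | intermediate
12 | (3S,4S)-3-[(2,5-dimethoxy-3-methylphenyl)methyl]-3,4-dimethyloxan-2-ol (both anomers) | COc1cc(C)c(OC)c(C[C@]2(C)C(O)OCC[C@@H]2C)c1 | intermediate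
13 | (3S,4S)-4-[(2,5-dimethoxy-3-methylphenyl)methyl]-3,4-dimethylhex-5-yn-1-ol | COc1cc(C)c(OC)c(C[C@](C)(C#C)[C@@H](C)CCO)c1 | intermediate
14 | 1-[(2S,3S)-2-ethynyl-5-iodo-2,3-dimethylpentyl]-2,5-dimethoxy-3-methylbenzene | COc1cc(C)c(OC)c(C[C@](C)(C#C)[C@@H](C)CCI)c1 | intermediate
15 | chlorobis(cyclopentadienyl)[(1E,3S,4S)-3-[(2,5-dimethoxy-3-methylphenyl)methyl]-6-iodo-3,4-dimethylhex-1-en-1-yl]zirconium | COc1cc(C)c(OC)c(C[C@](C)(/C=C/[Zr](Cl)(C2C=CC=C2)C2C=CC=C2)[C@@H](C)CCI)c1 | intermediate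
16 | 1-[(2S,3S)-5-iodo-2-[(E)-2-iodoethenyl]-2,3-dimethylpentyl]-2,5-dimethoxy-3-methylbenzene | COc1cc(C)c(OC)c(C[C@](C)(/C=C/I)[C@@H](C)CCI)c1 | intermediate
17 | 1-[(2S,3S)-2-[(E)-2-iodoethenyl]-2,3-dimethylhept-6-yn-1-yl]-2,5-dimethoxy-3-methylbenzene | COc1cc(C)c(OC)c(C[C@](C)(/C=C/I)[C@@H](C)CCC#C)c1 | intermediate
18 | [(1E,5S,6S,7E)-6-[(2,5-dimethoxy-3-methylphenyl)methyl]-8-iodo-2,5,6-trimethylocta-1,7-dien-1-yl]dimethylalane | COc1cc(C)c(OC)c(C[C@](C)(/C=C/I)[C@@H](C)CC/C(C)=C/[Al](C)C)c1 | intermediate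
19 | methyl (2E,6S,7S,8E)-7-[(2,5-dimethoxy-3-methylphenyl)methyl]-9-iodo-3,6,7-trimethylnona-2,8-dienoate | COc1cc(C)c(OC)c(C[C@](C)(/C=C/I)[C@@H](C)CC/C(C)=C/C(=O)OC)c1 | intermediate
20 | 3-methylbuta-1,2-diene | CC(C)=C=C | starting material
21 | (3-methylbuta-1,2-dien-1-yl)lithium | CC(C)=C=C[Li] | intermediate
22 | bromo(3-methylbuta-1,2-dien-1-yl)zinc | CC(C)=C=C[Zn]Br | intermediate
23 | methyl (2E,6S,7S,8E)-7-[(2,5-dimethoxy-3-methylphenyl)methyl]-3,6,7,12-tetramethyltrideca-2,8,10,11-tetraenoate | COc1cc(C)c(OC)c(C[C@](C)(/C=C/C=C=C(C)C)[C@@H](C)CC/C(C)=C/C(=O)OC)c1 | intermediate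
24 | (2E,6S,7S,8E)-7-[(2,5-dimethoxy-3-methylphenyl)methyl]-3,6,7,12-tetramethyltrideca-2,8,10,11-tetraen-1-ol | COc1cc(C)c(OC)c(C[C@](C)(/C=C/C=C=C(C)C)[C@@H](C)CC/C(C)=C/CO)c1 | intermediate
25 | (2E,6S,7S,8E)-7-[(2,5-dimethoxy-3-methylphenyl)methyl]-3,6,7,12-tetramethyltrideca-2,8,10,11-tetraenal | COc1cc(C)c(OC)c(C[C@](C)(/C=C/C=C=C(C)C)[C@@H](C)CC/C(C)=C/C=O)c1 | intermediate
26 | (1S,4aR,5S,6S,8aR)-5-[(2,5-dimethoxy-3-methylphenyl)methyl]-5,6,8a-trimethyl-2-(propan-2-ylidene)-1,2,4a,5,6,7,8,8a-octahydronaphthalene-1-carbaldehyde | COc1cc(C)c(OC)c(C[C@]2(C)[C@H]3C=CC(=C(C)C)[C@@H](C=O)[C@]3(C)CC[C@@H]2C)c1 | intermediate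
27 | methyl (2E)-3-[(1S,4aR,5S,6S,8aR)-5-[(2,5-dimethoxy-3-methylphenyl)methyl]-5,6,8a-trimethyl-2-(propan-2-ylidene)-1,2,4a,5,6,7,8,8a-octahydronaphthalen-1-yl]prop-2-enoate | COc1cc(C)c(OC)c(C[C@]2(C)[C@H]3C=CC(=C(C)C)[C@@H](/C=C/C(=O)OC)[C@]3(C)CC[C@@H]2C)c1 | intermediate
28 | methyl 3-[(1S,4aR,5S,6S,8aR)-5-[(2,5-dimethoxy-3-methylphenyl)methyl]-5,6,8a-trimethyl-2-(propan-2-ylidene)decahydronaphthalen-1-yl]propanoate | COc1cc(C)c(OC)c(C[C@]2(C)[C@H]3CCC(=C(C)C)[C@@H](CCC(=O)OC)[C@]3(C)CC[C@@H]2C)c1 | intermediate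
29 | 3-[(1S,4aR,5S,6S,8aR)-5-[(2,5-dimethoxy-3-methylphenyl)methyl]-5,6,8a-trimethyl-2-(propan-2-ylidene)decahydronaphthalen-1-yl]propanoic acid | COc1cc(C)c(OC)c(C[C@]2(C)[C@H]3CCC(=C(C)C)[C@@H](CCC(=O)O)[C@]3(C)CC[C@@H]2C)c1 | intermediate
30 | 3-[(1S,4aR,5S,6S,8aR)-5,6,8a-trimethyl-5-[(5-methyl-3,6-dioxocyclohexa-1,4-dien-1-yl)methyl]-2-(propan-2-ylidene)decahydronaphthalen-1-yl]propanoic acid | CC1=CC(=O)C=C(C[C@]2(C)[C@H]3CCC(=C(C)C)[C@@H](CCC(=O)O)[C@]3(C)CC[C@@H]2C)C1=O | intermediate
31 | 3-[(1S,4aR,5S,6S,8aR)-5-[(2,5-dihydroxy-3-methylphenyl)methyl]-5,6,8a-trimethyl-2-(propan-2-ylidene)decahydronaphthalen-1-yl]propanoic acid | Cc1cc(O)cc(C[C@]2(C)[C@H]3CCC(=C(C)C)[C@@H](CCC(=O)O)[C@]3(C)CC[C@@H]2C)c1O | intermediate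
32 | 3-[(1S,4aR,5S,6S,8aR)-5-[(5-acetyloxy-2-hydroxy-3-methylphenyl)methyl]-5,6,8a-trimethyl-2-(propan-2-ylidene)decahydronaphthalen-1-yl]propanoic acid (CNP0144688.1) | CC(=O)Oc1cc(C)c(O)c(C[C@]2(C)[C@H]3CCC(=C(C)C)[C@@H](CCC(=O)O)[C@]3(C)CC[C@@H]2C)c1 | target

**Count and risks**

Total step count: 21. Longest linear sequence: 20 steps (1 to 32; the lactone branch from 5 joins at step 5).

Steps most likely to fail:

- **Step 16.** The cycloaddition may show poor facial discrimination between the two chair arrangements of the C6–C9 tether, because the C8 methyl has to sit pseudoaxial in the wanted one. The fallback sets out from ester 23 and adds a second, auxiliary-based control element. Saponification (LiOH) should give the tetraenoic acid F1. Acylation of lithiated (4R)-4-benzyl-1,3-oxazolidin-2-one through the pivaloyl mixed anhydride should give the N-acyloxazolidinone F2. The Me2AlCl-promoted cycloaddition of the chelated imide, in which the benzyl group shields the si face of C4 and so reinforces the bias of C8/C9, should give the cycloadduct imide F3. LiBH4 reduction should release the auxiliary and give the primary alcohol F4, and Dess–Martin oxidation returns to the route at aldehyde 26.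

- **Step 17.** Olefination of the hindered aldehyde may be slow, with epimerisation at C4 through enolisation on prolonged heating. The fallback sets out from aldehyde 26 and replaces the olefination by addition and elimination. Reformatsky addition (BrCH2CO2Me, Zn, THF), whose zinc enolate is small and weakly basic, should give the β-hydroxy ester F5 as both carbinol epimers. MsCl/Et3N should give the mesylate F6, and DBU-induced elimination, which no longer involves a carbonyl next to C4, returns to the route at enoate 27.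

- **Step 13.** The zinc reagent may couple through its propargylic terminus or homocouple. The fallback sets out from alkenyl iodide 19 and builds the allene by reduction instead. Sonogashira coupling with 2-methylbut-3-yn-2-ol (PdCl2(PPh3)2, CuI, Et3N) should give the enynol F7. LiN(SiMe3)2 and ClCO2Me should give the methyl carbonate F8. Pd2(dba)3/PBu3 with HCO2NH4 should then deliver hydride with 1,3-transposition to the allene and return to the route at vinylallene ester 23.

Further compounds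

F1 | step 16 | (2E,6S,7S,8E)-7-[(2,5-dimethoxy-3-methylphenyl)methyl]-3,6,7,12-tetramethyltrideca-2,8,10,11-tetraenoic acid | COc1cc(C)c(OC)c(C[C@](C)(/C=C/C=C=C(C)C)[C@@H](C)CC/C(C)=C/C(=O)O)c1
F2 | step 16 | (4R)-4-benzyl-3-[(2E,6S,7S,8E)-7-[(2,5-dimethoxy-3-methylphenyl)methyl]-3,6,7,12-tetramethyltrideca-2,8,10,11-tetraenoyl]-1,3-oxazolidin-2-one | COc1cc(C)c(OC)c(C[C@](C)(/C=C/C=C=C(C)C)[C@@H](C)CC/C(C)=C/C(=O)N2C(=O)OC[C@H]2Cc2ccccc2)c1
F3 | step 16 | (4R)-4-benzyl-3-{[(1S,4aR,5S,6S,8aR)-5-[(2,5-dimethoxy-3-methylphenyl)methyl]-5,6,8a-trimethyl-2-(propan-2-ylidene)-1,2,4a,5,6,7,8,8a-octahydronaphthalen-1-yl]carbonyl}-1,3-oxazolidin-2-one | COc1cc(C)c(OC)c(C[C@]2(C)[C@H]3C=CC(=C(C)C)[C@@H](C(=O)N4C(=O)OC[C@H]4Cc4ccccc4)[C@]3(C)CC[C@@H]2C)c1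
F4 | step 16 | [(1S,4aR,5S,6S,8aR)-5-[(2,5-dimethoxy-3-methylphenyl)methyl]-5,6,8a-trimethyl-2-(propan-2-ylidene)-1,2,4a,5,6,7,8,8a-octahydronaphthalen-1-yl]methanol | COc1cc(C)c(OC)c(C[C@]2(C)[C@H]3C=CC(=C(C)C)[C@@H](CO)[C@]3(C)CC[C@@H]2C)c1
F5 | step 17 | methyl 3-hydroxy-3-[(1S,4aR,5S,6S,8aR)-5-[(2,5-dimethoxy-3-methylphenyl)methyl]-5,6,8a-trimethyl-2-(propan-2-ylidene)-1,2,4a,5,6,7,8,8a-octahydronaphthalen-1-yl]propanoate | COc1cc(C)c(OC)c(C[C@]2(C)[C@H]3C=CC(=C(C)C)[C@@H](C(O)CC(=O)OC)[C@]3(C)CC[C@@H]2C)c1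
F6 | step 17 | methyl 3-(methanesulfonyloxy)-3-[(1S,4aR,5S,6S,8aR)-5-[(2,5-dimethoxy-3-methylphenyl)methyl]-5,6,8a-trimethyl-2-(propan-2-ylidene)-1,2,4a,5,6,7,8,8a-octahydronaphthalen-1-yl]propanoate | COc1cc(C)c(OC)c(C[C@]2(C)[C@H]3C=CC(=C(C)C)[C@@H](C(OS(C)(=O)=O)CC(=O)OC)[C@]3(C)CC[C@@H]2C)c1
F7 | step 13 | methyl (2E,6S,7S,8E)-7-[(2,5-dimethoxy-3-methylphenyl)methyl]-12-hydroxy-3,6,7,12-tetramethyltrideca-2,8-dien-10-ynoate | COc1cc(C)c(OC)c(C[C@](C)(/C=C/C#CC(C)(C)O)[C@@H](C)CC/C(C)=C/C(=O)OC)c1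
F8 | step 13 | methyl (2E,6S,7S,8E)-7-[(2,5-dimethoxy-3-methylphenyl)methyl]-12-[(methoxycarbonyl)oxy]-3,6,7,12-tetramethyltrideca-2,8-dien-10-ynoate | COc1cc(C)c(OC)c(C[C@](C)(/C=C/C#CC(C)(C)OC(=O)OC)[C@@H](C)CC/C(C)=C/C(=O)OC)c1
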